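**Retrosynthetic overview**
1. Xanthogalenol ⇒ 8-prenyl-5-hydroxy-7-methoxyflavanone by base-mediated retro-oxa-Michael (E1cB) ring-opening; the chalcone C=C is unmasked, not made by Claisen–Schmidt aldol.
2. 8-Prenyl flavanone ⇒ 5-O-prenyl flavanone by a Eu(III)-catalysed para-Claisen/Cope cascade (O→C6→C8 prenyl transfer).
3. 5-O-Prenyl ether ⇒ 4'-O-acetylsakuranetin (Mitsunobu) ⇒ sakuranetin ⇒ naringenin (selective 7-O-methylation).
4. No ring is formed: both arenes and the pyranone are bought intact in naringenin. The pyranone differentiates the two ortho oxygens of the A-ring and is the only ring broken, in the last step.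
5. Any normal-prenyl flavanone (C6 or C8) opens to the same chalcone, because the two ortho-OH groups of the product are equivalent by rotation.

Assumption: the target has no stereocentre, so "single enantiomer" is taken to mean the single (E)-alkene isomer shown. Flavanone intermediates are used as racemates, since C2 is destroyed in the last step.

Only compounds that contribute atoms are numbered; PPh3, DIAD, Eu(fod)3 and bases appear in the conditions only. The route is built by analogy to known flavanone chemistry and has not been run on this exact substrate.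

**Step 1**
Reactants: 1 (±)-naringenin (5,7-dihydroxy-2-(4-hydroxyphenyl)chroman-4-one); 2 dimethyl sulfate
Product: 3 (±)-sakuranetin (5-hydroxy-2-(4-hydroxyphenyl)-7-methoxychroman-4-one)
Conditions: Me2SO4 (1.05 equiv), K2CO3 (1.0 equiv), acetone, rt, 12 h
Reagents that add atoms: dimethyl sulfate, COS(=O)(=O)OC
Why: Chemoselective Williamson O-methylation; the 7-OH, para to the C4 carbonyl, is far more acidic than the 4'-OH and the chelated 5-OH, so one equivalent of weak base gives only the 7-phenoxide.

**Step 2**
Reactants: 3 (±)-sakuranetin; 4 acetic anhydride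
Product: 5 (±)-4'-O-acetylsakuranetin (4-(5-hydroxy-7-methoxy-4-oxochroman-2-yl)phenyl acetate)
Conditions: Ac2O (1.1 equiv), pyridine, CH2Cl2, 0 °C → rt
Reagents that add atoms: acetic anhydride, CC(=O)OC(C)=O
Why: Selective O-acylation of the only non-chelated phenol; the peri 5-OH is hydrogen-bonded to C4=O and is not acetylated under stoichiometric mild conditions.

**Step 3**
Reactants: 5 (±)-4'-O-acetylsakuranetin; 6 prenol (3-methylbut-2-en-1-ol)
Product: 7 (±)-5-O-prenyl-4'-O-acetylsakuranetin (4-(7-methoxy-5-[(3-methylbut-2-en-1-yl)oxy]-4-oxochroman-2-yl)phenyl acetate)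
Conditions: prenol (1.5 equiv), PPh3 (1.5 equiv), DIAD (1.5 equiv), THF, 0 °C → rt
Reagents that add atoms: prenol, CC(C)=CCO (delivers C5H9; its oxygen leaves as Ph3P=O)
Why: Mitsunobu etherification alkylates the chelated phenol at oxygen (SN2, no SN2′) under neutral conditions that neither open the flavanone nor cleave the aryl acetate.

**Step 4 (key step)**
Reactants: 7 (±)-5-O-prenyl-4'-O-acetylsakuranetin
Product: 8 (±)-8-prenyl-4'-O-acetylsakuranetin (4-(5-hydroxy-7-methoxy-8-(3-methylbut-2-en-1-yl)-4-oxochroman-2-yl)phenyl acetate)
Conditions: Eu(fod)3 (10 mol %), CHCl3, 60 °C, sealed tube, Ar, ~20 h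
Reagents that add atoms: none
Why: Lewis-acid-catalysed aromatic Claisen/Cope (para-Claisen) cascade; Eu(III) chelated by C4=O/O5 accelerates the [3,3] shift to C6, and the 6-(1,1-dimethylallyl) dienone undergoes a second [3,3] (Cope) shift to C8 before rearomatising, giving a normal prenyl group (the minor 6-(1,1-dimethylallyl) phenol is removed by chromatography).

**Step 5 (key step)**
Reactants: 8 (±)-8-prenyl-4'-O-acetylsakuranetin
Product: 9 xanthogalenol ((E)-1-[2,6-dihydroxy-4-methoxy-3-(3-methylbut-2-en-1-yl)phenyl]-3-(4-hydroxyphenyl)prop-2-en-1-one)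
Conditions: KOH (20% w/v), degassed MeOH–H2O, Ar, 40–50 °C, ~1 h; then poured into ice-cold 1 M HCl (pH 3–4, 0 °C) and extracted at once with EtOAc
Reagents that add atoms: none
Why: Acetate saponification followed by E1cB retro-oxa-Michael ring-opening (C3 enolate expels the O1 phenoxide) gives the chalcone polyphenolate, which is favoured at high pH, and the reversible opening delivers the thermodynamic (E)-enone; fast cold acidification is needed because re-cyclisation is fastest near neutral pH.

**Compound list**
1 | (±)-naringenin | O=C1CC(c2ccc(O)cc2)Oc2cc(O)cc(O)c12 | starting material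
2 | dimethyl sulfate | COS(=O)(=O)OC | starting material (reagent)
3 | (±)-sakuranetin | O=C1CC(c2ccc(O)cc2)Oc2cc(OC)cc(O)c12 | intermediate
4 | acetic anhydride | CC(=O)OC(C)=O | starting material (reagent)
5 | (±)-4'-O-acetylsakuranetin | CC(=O)Oc1ccc(cc1)C1CC(=O)c2c(O)cc(OC)cc2O1 | intermediate
6 | prenol (3-methylbut-2-en-1-ol) | CC(C)=CCO | starting material (reagent)
7 | (±)-5-O-prenyl-4'-O-acetylsakuranetin | CC(=O)Oc1ccc(cc1)C1CC(=O)c2c(OCC=C(C)C)cc(OC)cc2O1 | intermediate
8 | (±)-8-prenyl-4'-O-acetylsakuranetin | CC(=O)Oc1ccc(cc1)C1CC(=O)c2c(O)cc(OC)c(CC=C(C)C)c2O1 | intermediate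
9 | xanthogalenol | COc1cc(O)c(C(=O)/C=C/c2ccc(O)cc2)c(O)c1CC=C(C)C | target

**Total steps:** 5. **Longest linear sequence:** 5 (fully linear from naringenin).

**Three steps most likely to fail, with fallbacks**
1. **Step 5, ring-opening.** The 2',6'-dihydroxychalcone can re-close to the 6- or 8-prenyl flavanone on work-up, and retro-aldol can occur on prolonged heating in base. Fallback: trap instead of quench. Open the ring under anhydrous conditions in the presence of a silylating agent (TBSCl/DBU, DMF) to isolate the tris-O-TBS chalcone, then desilylate with AcOH-buffered TBAF at −20 °C so no free phenoxide is present.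
2. **Step 4, Claisen/Cope.** Rearomatisation of the C6 dienone may outrun the Cope step and give mainly the reverse-prenyl isomer. Fallback: replace steps 2–4 with direct Friedel–Crafts C-prenylation of sakuranetin 3 (prenol/ZnCl2 in EtOAc, or 2-methylbut-3-en-2-ol/BF3·OEt2 in dioxane). This gives a 6-/8-prenyl mixture in modest yield, but both isomers converge on 9 in step 5.
3. **Step 1, mono-methylation.** Over-methylation at the 4'-OH or base-induced opening may lower the yield. Fallback: protect first, then unmask. Make 7,4'-di-O-acetylnaringenin (Ac2O/pyridine), remove the more labile 7-OAc selectively (PhSH/imidazole, NMP), and methylate the free 7-OH (MeI/K2CO3) to reach 5 directly.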